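The constants are those of an exercise; the rest is arithmetic.

By the time you read this the flask had been stirring for a while, so I left you this note.

    starting material + free catalyst ⇌ free catalyst + intermediate (K1 = 2.8, k1 = 0.60 M⁻¹ s⁻¹)
    partner + second catalyst + intermediate → second catalyst + product (k2 = 1.9 M⁻² s⁻¹)
    2 partner → homo dimer (k3 = 3.9 × 10⁻⁴ M⁻¹ s⁻¹)

starting material 0.36 M; partner 1.30 equiv; free catalyst 5 mol%; second catalyst 0.15 mol%; time 30 min

- where a step has two of a species, its rate is k times that concentration squared, and two are used at each turn
- the reaction counts as stopped when no species that holds the starting material changes by six tenths of a point or more over the second half of the time
- run time (flask): 30 min

- the state of affairs at 30 min: stopped, and by what, or still going (it is still moving / forward and back rates have come level / all of the starting material has reacted / no working catalyst is left / the partner has run out first)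
- amount of product at 30 min, in percent of the starting material charged
- amount of intermediate at 30 min, in percent of the starting material charged

I turned the constants into times. The pool time came to 47.1 min: it is one over the second step's constant times c(second catalyst) times c(partner), at the charged amounts, stretched by the share of the pool that is intermediate at equilibrium, and it is the lifetime, at charged partner, of the pool of starting material and intermediate on its way to product. The forward half-life of starting material was 1.1 min, far shorter, so I held the first step as a pre-equilibrium. But c(partner) sinks too: its first half-life by the homo dimer step alone, 45.7 min, is about as long as the pool time. Averaged along that fall, the 30 min counted as 23.1 min at full partner. That gave me 38.7% product and 45.2% intermediate, with 15 percentage points of the product still arriving in the second half. So I expected the flask still moving at 30 min: don't take the quick first minutes for the whole run, and leave the flask alone.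

The forecast stood lower in product than I did: it is still moving, 31% product (29% to 33.5%) and 50% intermediate (48% to 52%), and it said “Homo-dimerisation eats the partner at about the same pace”.

The simulation said it is still moving, with 32.7% product and 49.4% intermediate.

Against the pool time, that product is worth 18.7 min at full partner, not my 23.1 min. At 30.0 min the flask used partner 1.1 times as fast for product as for homo dimer, and my reckoning, which let partner fall by the homo dimer step, kept 60.4% of it where the flask had 44%.

In the neighbour flask with 0.14 M starting material, equivalents, loadings and time held, the pool time is 311 min, which by the same reckoning promises 8.22% product. That neighbour flask gave 7.15%.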